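**Retrosynthetic overview**
1. The target is 4'-O-methylcupressuflavone, two flavones joined C8–C8''. Rings C and C'' are the same 2-aryl-4-pyranone fused to phloroglucinol rings A and A''. Rings B and B'' differ only at O-4' (methyl) and O-4''' (hydrogen), so they map onto two para-oxygenated benzaldehydes.
2. Last operation: the three benzyl ethers (O-7, O-7'', O-4''') and the two carbonyl-chelated methyl ethers (O-5, O-5'') are removed from protected biflavone 14.
3. Key disconnection: O1–C2 and O1''–C2'' of 14 are cut together and lead back to bis(2-hydroxychalcone) 12. Rings C and C'' are the only rings built, and they form last, in one flask.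
4. The two enone C=C bonds of 12 come from successive Claisen–Schmidt condensations of the symmetric diacetylbiphenyl 8 with aldehydes 9 and 11.
5. Compound 8 comes from biaryl tetraol 5 by double C-acetylation and selective O-benzylation. The axis (future C8–C8'') is made first, by oxidative homocoupling of lithiated 5-methoxyresorcinol bis-MOM ether.

Key step: step 8

Assumption: the SMILES gives no descriptor for the C8–C8'' axis, so every biaryl from 7 onward is carried as the racemate.

**Step 1**
Reactants: 1 5-methoxyresorcinol
Product: 2 1-methoxy-3,5-bis(methoxymethoxy)benzene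
Conditions: NaH (2.4 equiv), MOMCl (2.4 equiv), DMF, 0 °C to rt
Reagents that add atoms: chloromethyl methyl ether (MOMCl), COCCl
Why: Williamson-type O-alkylation of the bis-phenoxide with the hard electrophile MOMCl should occur at oxygen rather than carbon, and it installs the two chelating groups that later steer metalation to the carbon between them.

**Step 2**
Reactants: 2 1-methoxy-3,5-bis(methoxymethoxy)benzene (two molecules)
Product: 4 4,4'-dimethoxy-2,2',6,6'-tetrakis(methoxymethoxy)biphenyl, via aryllithium 3 (not isolated)
Conditions: n-BuLi (1.1 equiv), THF, 0 °C to rt; then anhydrous CuCl2 (1.3 equiv), −78 °C to rt, Ar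
Reagents that add atoms: none
Why: Directed ortho-metalation should take the proton at C2, which lies between two chelating OMOM groups that outrank OMe as directors, and oxidative homocoupling of 2,6-dialkoxyaryllithiums with CuCl2 (divalent copper reduced to monovalent copper) is an established route to tetra-ortho-oxygenated biphenyls that here places both methoxy groups para to the new axis.

**Step 3**
Reactants: 4 4,4'-dimethoxy-2,2',6,6'-tetrakis(methoxymethoxy)biphenyl
Product: 5 4,4'-dimethoxybiphenyl-2,2',6,6'-tetraol
Conditions: conc. HCl (cat.), MeOH, 45 °C, Ar
Reagents that add atoms: none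
Why: Acid-catalysed transacetalisation (standard MOM cleavage) passes the methoxymethyl units to methanol as dimethoxymethane, so no formaldehyde equivalent remains to attack the nucleophilic rings, and the aryl methyl ethers are inert to dilute HCl.

**Step 4**
Reactants: 5 4,4'-dimethoxybiphenyl-2,2',6,6'-tetraol; 6 acetic anhydride
Product: 7 3,3'-diacetyl-4,4'-dimethoxybiphenyl-2,2',6,6'-tetraol (racemic axis)
Conditions: Ac2O (2.1 equiv), BF3·OEt2 (as medium), 0 to 45 °C, Ar; aq. NaOAc quench
Reagents that add atoms: none
Why: In this Friedel–Crafts C-acetylation of a phloroglucinol-type ring (any aryl acetate formed first converges by Fries migration), C3 and C5 of each ring are equivalent and the carbon para to OMe is taken by the axis, so only one regioisomer can form, the first acetyl deactivates its own ring and sends the second to the other ring, and BF3 is preferred to AcCl/AlCl3 because AlCl3 could cleave the methyl ether ortho to the new ketone and so destroy the later regiocontrol.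

**Step 5**
Reactants: 7 3,3'-diacetyl-4,4'-dimethoxybiphenyl-2,2',6,6'-tetraol
Product: 8 3,3'-diacetyl-6,6'-bis(benzyloxy)-4,4'-dimethoxybiphenyl-2,2'-diol
Conditions: BnBr (2.1 equiv), K2CO3 (2.2 equiv), acetone, reflux
Reagents that add atoms: benzyl bromide, BrCc1ccccc1
Why: This is a chemoselective Williamson etherification, as in the 4-O-benzylation of 2,4-dihydroxyacetophenones, in which the 6- and 6'-hydroxyls (para to acetyl, more acidic, not hydrogen-bonded) are alkylated under weak base while the 2- and 2'-hydroxyls stay locked in a hydrogen bond to the neighbouring acetyl carbonyl.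

**Step 6**
Reactants: 8 3,3'-diacetyl-6,6'-bis(benzyloxy)-4,4'-dimethoxybiphenyl-2,2'-diol; 9 4-(benzyloxy)benzaldehyde
Product: 10 mono-chalcone, (E)-1-[3'-acetyl-6,6'-bis(benzyloxy)-2,2'-dihydroxy-4,4'-dimethoxybiphenyl-3-yl]-3-[4-(benzyloxy)phenyl]prop-2-en-1-one
Conditions: 9 (0.7 equiv, slow addition), 50% aq. KOH, EtOH–THF, rt; cold dilute HCl; chromatography, recovered 8 recycled
Reagents that add atoms: none
Why: In this Claisen–Schmidt condensation (aldol addition, then E1cB dehydration to the conjugated (E)-enone) the two acetyl groups are equivalent and electronically insulated by the twisted axis, so the distribution is statistical and is managed by keeping 9 limiting, separating the coloured mono-chalcone and recycling unchanged 8.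

**Step 7**
Reactants: 10 mono-chalcone; 11 4-methoxybenzaldehyde
Product: 12 mixed bis-chalcone, (E)-1-[6,6'-bis(benzyloxy)-3'-{(E)-3-[4-(benzyloxy)phenyl]acryloyl}-2,2'-dihydroxy-4,4'-dimethoxybiphenyl-3-yl]-3-(4-methoxyphenyl)prop-2-en-1-one
Conditions: 11 (3 equiv), 50% aq. KOH, EtOH–THF, rt; cold dilute HCl
Reagents that add atoms: none
Why: This second Claisen–Schmidt condensation acts on the only remaining enolisable ketone and is driven to completion with an excess of cheap, easily removed 11, while the enone already present has no acidic alpha-hydrogen and should not exchange by retro-aldol at room temperature, and the new alkene is again (E) through E1cB dehydration.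

**Step 8**
Reactants: 12 mixed bis-chalcone
Product: 14 7,7''-bis(benzyloxy)-2''-[4-(benzyloxy)phenyl]-5,5''-dimethoxy-2-(4-methoxyphenyl)-8,8''-bi(4H-chromene)-4,4''-dione (protected biflavone), via bis-flavanone 13 (not isolated)
Conditions: I2 (0.2 equiv), DMSO, 120–130 °C, Ar; aq. Na2S2O3 wash
Reagents that add atoms: none
Why: Each free phenol at C2/C2' of the biphenyl adds to the beta-carbon of its own (E)-enone in a reversible 6-endo-trig oxa-Michael addition, which forms O1–C2 and O1''–C2'' and closes rings C and C'' at the flavanone level (13). Iodine then dehydrogenates each flavanone (alpha-iodination of the enol at C3/C3'' followed at once by loss of HI), which drains the equilibrium towards the aromatic 4-pyranones, while DMSO oxidises HI back to I2 with release of Me2S and water, so iodine is needed only in catalytic amount. The closest known reaction type is the I2/DMSO oxidative cyclisation of 2'-hydroxychalcones to flavones, applied here to two independent arms of one molecule. The selectivity required is regiochemical, since closure must use the oxygen beside the axis for the linkage to end up 8,8''; the substrate secures this because on each ring the other oxygen ortho to the acyl group is a methyl ether and the benzyl ether oxygen sits para to the acyl group, out of reach of the enone. The two C2 stereocentres of 13 arise without control and are erased by the dehydrogenation, so no stereocentre remains and the axis stays racemic. Because the twisted axis insulates the arms, they should react independently, and heating is continued until mono-cyclised and flavanone-level material has been consumed.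

**Step 9**
Reactants: 14 protected biflavone
Product: 15 4'-O-methylcupressuflavone (target CNP0322111.0)
Conditions: BCl3 (1 M in CH2Cl2, 12 equiv), pentamethylbenzene (10 equiv), CH2Cl2, −78 °C to rt; then aq. HCl–THF, rt
Reagents that add atoms: none
Why: BCl3 with pentamethylbenzene as a non-basic cation scavenger is a known low-temperature debenzylation of aryl benzyl ethers (the scavenger intercepts benzyl cations that would otherwise C-benzylate C6/C6''), and on warming BCl3 held at each C4 carbonyl cleaves only the peri 5-methyl ether, a known chelation-directed demethylation of 5-methoxyflavones, whereas the unchelated 4'-methyl ether, whose oxygen is made less basic by conjugation with the complexed pyranone, should persist.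

**Compound list**
1 | 5-methoxyresorcinol | COc1cc(O)cc(O)c1 | starting material
2 | 1-methoxy-3,5-bis(methoxymethoxy)benzene | COCOc1cc(OC)cc(OCOC)c1 | intermediate
3 | 4-methoxy-2,6-bis(methoxymethoxy)phenyllithium | [Li]c1c(OCOC)cc(OC)cc1OCOC | intermediate (not isolated)
4 | 4,4'-dimethoxy-2,2',6,6'-tetrakis(methoxymethoxy)biphenyl | COCOc1cc(OC)cc(OCOC)c1-c1c(OCOC)cc(OC)cc1OCOC | intermediate
5 | 4,4'-dimethoxybiphenyl-2,2',6,6'-tetraol | COc1cc(O)c(-c2c(O)cc(OC)cc2O)c(O)c1 | intermediate
6 | acetic anhydride | CC(=O)OC(C)=O | starting material
7 | 3,3'-diacetyl-4,4'-dimethoxybiphenyl-2,2',6,6'-tetraol (racemic axis) | CC(=O)c1c(OC)cc(O)c(-c2c(O)cc(OC)c(C(C)=O)c2O)c1O | intermediate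
8 | 3,3'-diacetyl-6,6'-bis(benzyloxy)-4,4'-dimethoxybiphenyl-2,2'-diol (racemic axis) | CC(=O)c1c(OC)cc(OCc2ccccc2)c(-c2c(OCc3ccccc3)cc(OC)c(C(C)=O)c2O)c1O | intermediate
9 | 4-(benzyloxy)benzaldehyde | O=Cc1ccc(OCc2ccccc2)cc1 | starting material
10 | mono-chalcone, (E)-4-(benzyloxy)cinnamoyl on one ring, acetyl on the other (racemic axis) | CC(=O)c1c(OC)cc(OCc2ccccc2)c(-c2c(OCc3ccccc3)cc(OC)c(C(=O)/C=C/c3ccc(OCc4ccccc4)cc3)c2O)c1O | intermediate
11 | 4-methoxybenzaldehyde | COc1ccc(C=O)cc1 | starting material
12 | mixed (E,E)-bis-chalcone (racemic axis) | COc1ccc(/C=C/C(=O)c2c(OC)cc(OCc3ccccc3)c(-c3c(OCc4ccccc4)cc(OC)c(C(=O)/C=C/c4ccc(OCc5ccccc5)cc4)c3O)c2O)cc1 | intermediate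
13 | bis-flavanone (mixture of diastereomers, C2 and C2'' not controlled) | COc1ccc(cc1)C1CC(=O)c2c(OC)cc(OCc3ccccc3)c(-c3c(OCc4ccccc4)cc(OC)c4C(=O)CC(Oc34)c3ccc(OCc4ccccc4)cc3)c2O1 | intermediate (not isolated)
14 | 7,7'',4'''-tri-O-benzyl-5,5''-di-O-methyl ether of the target (racemic axis) | COc1ccc(cc1)-c1cc(=O)c2c(OC)cc(OCc3ccccc3)c(-c3c(OCc4ccccc4)cc(OC)c4c(=O)cc(-c5ccc(OCc6ccccc6)cc5)oc34)c2o1 | intermediate
15 | 4'-O-methylcupressuflavone, 8-[5,7-dihydroxy-2-(4-hydroxyphenyl)-4-oxo-4H-chromen-8-yl]-5,7-dihydroxy-2-(4-methoxyphenyl)-4H-chromen-4-one | COc1ccc(-c2cc(=O)c3c(O)cc(O)c(-c4c(O)cc(O)c5c(=O)cc(-c6ccc(O)cc6)oc45)c3o2)cc1 | target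

Total step count: 9
Longest linear sequence: 9 steps (1 to 15)

**Steps most likely to fail**

1. **Step 4 (double C-acetylation of the free tetraol).**
   - Risk: acylation may stop at oxygen, a second acylation may occur on an already acylated ring, the 2,2'-diol may cyclodehydrate under acid to a dibenzofuran, or the electron-rich tetraol may oxidise in air.
   - Fallback: the acetyl groups are introduced by carbanion chemistry before the phenols are freed. Setting out from 4, n-BuLi/TMEDA (THF, 0 °C) should metalate each ring once at the carbon between OMOM and OMe and give 3,3'-dilithio-4,4'-dimethoxy-2,2',6,6'-tetrakis(methoxymethoxy)biphenyl F1. Addition of N-methoxy-N-methylacetamide and a cold dilute HCl quench should give 3,3'-diacetyl-4,4'-dimethoxy-2,2',6,6'-tetrakis(methoxymethoxy)biphenyl F2. HCl in MeOH then removes the four MOM groups, and the route is rejoined at 7.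

2. **Step 2 (metalation and oxidative homocoupling).**
   - Risk: chlorine transfer from CuCl2 or protonation of the hindered aryl-metal species may outrun aryl–aryl bond formation, and some metalation may occur between OMOM and OMe, which would feed regioisomeric biaryls into the mixture.
   - Fallback: the coupling is changed from oxidative to reductive. Setting out from aryllithium 3 (generated from 2 as in step 2), an I2 quench should give 2-iodo-5-methoxy-1,3-bis(methoxymethoxy)benzene F3. This can be purified, which also removes any regioisomer. Ullmann homocoupling with activated Cu powder in DMF at 150 °C, the classical entry to hexa-oxygenated biphenyls from 2,4,6-trialkoxyiodobenzenes, rejoins the route at 4.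

3. **Step 8 (double oxidative cyclisation).**
   - Risk: one arm may stall at the flavanone level, the electron-rich positions C6/C6'' may be iodinated, or HI may remove the methyl ether ortho to an acyl group before closure, which would allow ring closure in the wrong sense.
   - Fallback: ring closure and oxidation are separated and iodine is avoided. Setting out from 12, NaOAc in refluxing EtOH should close both arms by oxa-Michael addition, and bis-flavanone 13 is isolated as its diastereomer mixture. Hydride-abstraction dehydrogenation with DDQ in refluxing dioxane, which simple benzyl ethers tolerate, then rejoins the route at 14. This fallback makes no compound outside the list (F0).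

**Further compounds**
F1 | step 4 | 3,3'-dilithio-4,4'-dimethoxy-2,2',6,6'-tetrakis(methoxymethoxy)biphenyl | [Li]c1c(OC)cc(OCOC)c(-c2c(OCOC)cc(OC)c([Li])c2OCOC)c1OCOC
F2 | step 4 | 3,3'-diacetyl-4,4'-dimethoxy-2,2',6,6'-tetrakis(methoxymethoxy)biphenyl | CC(=O)c1c(OC)cc(OCOC)c(-c2c(OCOC)cc(OC)c(C(C)=O)c2OCOC)c1OCOC
F3 | step 2 | 2-iodo-5-methoxy-1,3-bis(methoxymethoxy)benzene | COCOc1cc(OC)cc(OCOC)c1I
F0 | step 8 | none | none
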